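**Retrosynthetic overview**
1. Target 18 ⇐ oxidation of the benzylic alcohol 17 (C7 = carbinol/carbonyl carbon, C8 = stereocentre, C9 = methyl); the C7 centre is sacrificed, so only C8 must be controlled.
2. C9 methyl ⇐ CH2OTs ⇐ CH2OH, the primary alcohol left after reductive removal of an oxazolidinone auxiliary (C7–OH masked as a TBS ether).
3. Key C7–C8 bond ⇐ Evans boron aldol of aryloxyacetyl imide 8 with 3,4,5-trimethoxybenzaldehyde 9; (S)-4-benzyl-2-oxazolidinone sets C8.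
4. Imide 8 ⇐ aryloxyacetic acid 5 ⇐ Williamson etherification of 4-allyl-2,6-dimethoxyphenol 1 with ethyl bromoacetate 2.
5. No ring is formed: both benzene rings are bought intact (in 1 and 9).

Assumption: the stereocentre of the target reads as (R) from the SMILES, and 4-allyl-2,6-dimethoxyphenol (methoxyeugenol) is bought as such.

**Route**

Step 1
Reactants: 1 4-allyl-2,6-dimethoxyphenol; 2 ethyl bromoacetate
Product: 3 ethyl 2-(4-allyl-2,6-dimethoxyphenoxy)acetate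
Conditions: K2CO3, acetone, reflux
Reagents that add atoms: none
Why: Williamson ether synthesis; the phenoxide alkylates the activated, unhindered α-bromo ester on oxygen under carbonate conditions that do not isomerise the allyl group.

Step 2
Reactants: 3 ethyl 2-(4-allyl-2,6-dimethoxyphenoxy)acetate
Product: 5 2-(4-allyl-2,6-dimethoxyphenoxy)acetic acid, via lithium carboxylate 4 (not isolated)
Conditions: LiOH·H2O, THF/H2O, rt; then 1 M HCl
Reagents that add atoms: lithium hydroxide monohydrate LiOH·H2O, [Li+].[OH-].O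
Why: Saponification of an unhindered ethyl ester followed by acidification; nothing else in the molecule is base- or acid-labile under these conditions.

Step 3
Reactants: 5 2-(4-allyl-2,6-dimethoxyphenoxy)acetic acid; 6 (S)-4-benzyl-2-oxazolidinone
Product: 8 (S)-4-benzyl-3-[2-(4-allyl-2,6-dimethoxyphenoxy)acetyl]oxazolidin-2-one, via mixed pivalic anhydride 7 (not isolated)
Conditions: PivCl, Et3N, THF, −20 °C; then LiCl, 6, −20 °C → rt
Reagents that add atoms: pivaloyl chloride, CC(C)(C)C(=O)Cl (its atoms stay only in 7)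
Why: N-acylation of the oxazolidinone through a mixed anhydride; the LiCl-activated auxiliary attacks the less hindered aryloxyacetyl carbonyl rather than the pivaloyl one.

Step 4
Reactants: 8 (S)-4-benzyl-3-[2-(4-allyl-2,6-dimethoxyphenoxy)acetyl]oxazolidin-2-one; 9 3,4,5-trimethoxybenzaldehyde
Product: 12 (S)-4-benzyl-3-[(2S,3R)-2-(4-allyl-2,6-dimethoxyphenoxy)-3-hydroxy-3-(3,4,5-trimethoxyphenyl)propanoyl]oxazolidin-2-one, via Z-dibutylboron enolate 10 (not isolated), via dibutylboron aldolate 11 (not isolated)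
Conditions: Bu2BOTf, iPr2NEt, CH2Cl2, −78 → 0 °C; 9, −78 → 0 °C; pH 7 phosphate buffer, MeOH, 30% H2O2, 0 °C
Reagents that add atoms: dibutylboron triflate, CCCCB(CCCC)OS(=O)(=O)C(F)(F)F (its Bu2B unit stays only in 10 and 11)
Why: Evans syn aldol; the Z-boron enolate adds to 9 through a closed Zimmerman–Traxler chair on the face opposite the benzyl group of the (S)-auxiliary, which sets C8 (2S in 12, R in the target after the CIP priority change), while the 3R carbinol centre is removed later.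

Step 5
Reactants: 12 (S)-4-benzyl-3-[(2S,3R)-2-(4-allyl-2,6-dimethoxyphenoxy)-3-hydroxy-3-(3,4,5-trimethoxyphenyl)propanoyl]oxazolidin-2-one
Product: 13 (S)-4-benzyl-3-[(2S,3R)-2-(4-allyl-2,6-dimethoxyphenoxy)-3-(tert-butyldimethylsilyloxy)-3-(3,4,5-trimethoxyphenyl)propanoyl]oxazolidin-2-one
Conditions: TBSOTf, 2,6-lutidine, CH2Cl2, −78 → 0 °C
Reagents that add atoms: tert-butyldimethylsilyl triflate, CC(C)(C)[Si](C)(C)OS(=O)(=O)C(F)(F)F
Why: Silyl ether protection; TBSOTf/2,6-lutidine silylates the hindered secondary alcohol without retro-aldol, so that later only the primary alcohol is sulfonylated and no oxetane can form.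

Step 6
Reactants: 13 (S)-4-benzyl-3-[(2S,3R)-2-(4-allyl-2,6-dimethoxyphenoxy)-3-(tert-butyldimethylsilyloxy)-3-(3,4,5-trimethoxyphenyl)propanoyl]oxazolidin-2-one
Product: 14 (2R,3R)-2-(4-allyl-2,6-dimethoxyphenoxy)-3-(tert-butyldimethylsilyloxy)-3-(3,4,5-trimethoxyphenyl)propan-1-ol
Conditions: LiBH4, MeOH (1 equiv), THF, 0 °C
Reagents that add atoms: none
Why: Reductive cleavage of the N-acyl oxazolidinone at the exocyclic carbonyl; alkene and silyl ether are inert, and C8 keeps its geometry (the descriptor changes from 2S to 2R only through CIP priorities).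

Step 7
Reactants: 14 (2R,3R)-2-(4-allyl-2,6-dimethoxyphenoxy)-3-(tert-butyldimethylsilyloxy)-3-(3,4,5-trimethoxyphenyl)propan-1-ol
Product: 15 (2R,3R)-2-(4-allyl-2,6-dimethoxyphenoxy)-3-(tert-butyldimethylsilyloxy)-3-(3,4,5-trimethoxyphenyl)propyl 4-methylbenzenesulfonate
Conditions: TsCl, Et3N, 4-(dimethylamino)pyridine (cat.), CH2Cl2, 0 °C → rt
Reagents that add atoms: 4-toluenesulfonyl chloride, Cc1ccc(cc1)S(=O)(=O)Cl
Why: Sulfonylation (tosylation) of the only free hydroxyl, a primary alcohol, under standard nucleophilic catalysis.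

Step 8
Reactants: 15 (2R,3R)-2-(4-allyl-2,6-dimethoxyphenoxy)-3-(tert-butyldimethylsilyloxy)-3-(3,4,5-trimethoxyphenyl)propyl 4-methylbenzenesulfonate
Product: 16 tert-butyl{[(1R,2R)-2-(4-allyl-2,6-dimethoxyphenoxy)-1-(3,4,5-trimethoxyphenyl)propyl]oxy}dimethylsilane
Conditions: LiEt3BH, THF, 0 °C → rt
Reagents that add atoms: none
Why: SN2 hydride displacement of a primary tosylate turns CH2OTs into the C9 methyl; the reaction occurs at the carbon next to C8, so the stereocentre is untouched, and the reagent has no B–H able to hydroborate the alkene.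

Step 9
Reactants: 16 tert-butyl{[(1R,2R)-2-(4-allyl-2,6-dimethoxyphenoxy)-1-(3,4,5-trimethoxyphenyl)propyl]oxy}dimethylsilane
Product: 17 (1R,2R)-2-(4-allyl-2,6-dimethoxyphenoxy)-1-(3,4,5-trimethoxyphenyl)propan-1-ol
Conditions: Bu4NF, THF, 0 °C → rt
Reagents that add atoms: none
Why: Fluoride-mediated desilylation driven by the Si–F bond; no carbonyl is present, so nothing can epimerise.

Step 10
Reactants: 17 (1R,2R)-2-(4-allyl-2,6-dimethoxyphenoxy)-1-(3,4,5-trimethoxyphenyl)propan-1-ol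
Product: 18 (R)-2-(4-allyl-2,6-dimethoxyphenoxy)-1-(3,4,5-trimethoxyphenyl)propan-1-one
Conditions: Dess–Martin periodinane, NaHCO3, CH2Cl2, 0 °C → rt; aq. Na2S2O3/NaHCO3 work-up
Reagents that add atoms: none
Why: Dess–Martin oxidation of the benzylic alcohol under bicarbonate buffering at or below rt gives the aryl ketone without enolising the α-aryloxy stereocentre C8 and leaves the allyl group and the electron-rich rings alone.

**Compound list**
1 | 4-allyl-2,6-dimethoxyphenol (methoxyeugenol) | C=CCc1cc(OC)c(O)c(OC)c1 | starting material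
2 | ethyl bromoacetate | CCOC(=O)CBr | starting material
3 | ethyl 2-(4-allyl-2,6-dimethoxyphenoxy)acetate | C=CCc1cc(OC)c(OCC(=O)OCC)c(OC)c1 | intermediate
4 | lithium 2-(4-allyl-2,6-dimethoxyphenoxy)acetate | C=CCc1cc(OC)c(OCC(=O)[O-])c(OC)c1.[Li+] | intermediate
5 | 2-(4-allyl-2,6-dimethoxyphenoxy)acetic acid | C=CCc1cc(OC)c(OCC(=O)O)c(OC)c1 | intermediate
6 | (S)-4-benzyl-2-oxazolidinone | O=C1N[C@@H](Cc2ccccc2)CO1 | starting material
7 | 2-(4-allyl-2,6-dimethoxyphenoxy)acetic pivalic anhydride | C=CCc1cc(OC)c(OCC(=O)OC(=O)C(C)(C)C)c(OC)c1 | intermediate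
8 | (S)-4-benzyl-3-[2-(4-allyl-2,6-dimethoxyphenoxy)acetyl]oxazolidin-2-one | C=CCc1cc(OC)c(OCC(=O)N2[C@@H](Cc3ccccc3)COC2=O)c(OC)c1 | intermediate
9 | 3,4,5-trimethoxybenzaldehyde | COc1cc(C=O)cc(OC)c1OC | starting material
10 | (S)-4-benzyl-3-[(Z)-2-(4-allyl-2,6-dimethoxyphenoxy)-1-(dibutylboryloxy)vinyl]oxazolidin-2-one | C=CCc1cc(OC)c(O/C=C(\OB(CCCC)CCCC)N2[C@@H](Cc3ccccc3)COC2=O)c(OC)c1 | intermediate
11 | (S)-4-benzyl-3-[(2S,3R)-2-(4-allyl-2,6-dimethoxyphenoxy)-3-(dibutylboryloxy)-3-(3,4,5-trimethoxyphenyl)propanoyl]oxazolidin-2-one | C=CCc1cc(OC)c(O[C@H](C(=O)N2[C@@H](Cc3ccccc3)COC2=O)[C@H](OB(CCCC)CCCC)c2cc(OC)c(OC)c(OC)c2)c(OC)c1 | intermediate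
12 | (S)-4-benzyl-3-[(2S,3R)-2-(4-allyl-2,6-dimethoxyphenoxy)-3-hydroxy-3-(3,4,5-trimethoxyphenyl)propanoyl]oxazolidin-2-one | C=CCc1cc(OC)c(O[C@H](C(=O)N2[C@@H](Cc3ccccc3)COC2=O)[C@H](O)c2cc(OC)c(OC)c(OC)c2)c(OC)c1 | intermediate
13 | (S)-4-benzyl-3-[(2S,3R)-2-(4-allyl-2,6-dimethoxyphenoxy)-3-(tert-butyldimethylsilyloxy)-3-(3,4,5-trimethoxyphenyl)propanoyl]oxazolidin-2-one | C=CCc1cc(OC)c(O[C@H](C(=O)N2[C@@H](Cc3ccccc3)COC2=O)[C@H](O[Si](C)(C)C(C)(C)C)c2cc(OC)c(OC)c(OC)c2)c(OC)c1 | intermediate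
14 | (2R,3R)-2-(4-allyl-2,6-dimethoxyphenoxy)-3-(tert-butyldimethylsilyloxy)-3-(3,4,5-trimethoxyphenyl)propan-1-ol | C=CCc1cc(OC)c(O[C@H](CO)[C@H](O[Si](C)(C)C(C)(C)C)c2cc(OC)c(OC)c(OC)c2)c(OC)c1 | intermediate
15 | (2R,3R)-2-(4-allyl-2,6-dimethoxyphenoxy)-3-(tert-butyldimethylsilyloxy)-3-(3,4,5-trimethoxyphenyl)propyl 4-methylbenzenesulfonate | C=CCc1cc(OC)c(O[C@H](COS(=O)(=O)c3ccc(C)cc3)[C@H](O[Si](C)(C)C(C)(C)C)c2cc(OC)c(OC)c(OC)c2)c(OC)c1 | intermediate
16 | tert-butyl{[(1R,2R)-2-(4-allyl-2,6-dimethoxyphenoxy)-1-(3,4,5-trimethoxyphenyl)propyl]oxy}dimethylsilane | C=CCc1cc(OC)c(O[C@H](C)[C@H](O[Si](C)(C)C(C)(C)C)c2cc(OC)c(OC)c(OC)c2)c(OC)c1 | intermediate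
17 | (1R,2R)-2-(4-allyl-2,6-dimethoxyphenoxy)-1-(3,4,5-trimethoxyphenyl)propan-1-ol | C=CCc1cc(OC)c(O[C@H](C)[C@H](O)c2cc(OC)c(OC)c(OC)c2)c(OC)c1 | intermediate
18 | (R)-2-(4-allyl-2,6-dimethoxyphenoxy)-1-(3,4,5-trimethoxyphenyl)propan-1-one | C=CCc1cc(OC)c(O[C@H](C)C(=O)c2cc(OC)c(OC)c(OC)c2)c(OC)c1 | target

**Step count**
Total steps: 10. Longest linear sequence: 10 steps (1/2 → 18); 6 and 9 are bought and enter at steps 3 and 4.

**Three steps most likely to fail, with fallbacks**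

Step 4 (aldol). The bulky aryloxy boron enolate and the electron-rich aldehyde may react sluggishly or with eroded facial control. The fallback sets out from acid 5 and comes back at 14. Acid 5 is coupled with (S)-4-benzylthiazolidine-2-thione (EDC·HCl, 4-(dimethylamino)pyridine, CH2Cl2) to give (S)-4-benzyl-3-[2-(4-allyl-2,6-dimethoxyphenoxy)acetyl]thiazolidine-2-thione F1. Its chlorotitanium enolate (TiCl4, iPr2NEt, N-methyl-2-pyrrolidinone, CH2Cl2, −78 → 0 °C) is more Lewis acidic and is expected to add to 9 in the same non-chelated Evans-syn sense, giving the aldol adduct (S)-4-benzyl-3-[(2S,3R)-2-(4-allyl-2,6-dimethoxyphenoxy)-3-hydroxy-3-(3,4,5-trimethoxyphenyl)propanoyl]thiazolidine-2-thione F2. The C8 configuration should be confirmed by correlation with 14. Silylation (TBSOTf, 2,6-lutidine) gives the silyl ether (S)-4-benzyl-3-[(2S,3R)-2-(4-allyl-2,6-dimethoxyphenoxy)-3-(tert-butyldimethylsilyloxy)-3-(3,4,5-trimethoxyphenyl)propanoyl]thiazolidine-2-thione F3. NaBH4 in THF/EtOH at 0 °C then cleaves the easily displaced thione auxiliary and delivers 14.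

Step 6 (reductive removal of the auxiliary from the hindered silyl ether 13). Endocyclic opening of the oxazolidinone or silyl migration may compete. The fallback sets out from 12 and comes back at 17 without a protecting group. LiBH4 (THF/H2O, 0 °C) on the unhindered free aldol 12 gives the diol (1R,2R)-2-(4-allyl-2,6-dimethoxyphenoxy)-1-(3,4,5-trimethoxyphenyl)propane-1,3-diol F4. Selective sulfonylation of the primary hydroxyl (TsCl, pyridine, 0 °C) gives the monotosylate (2R,3R)-2-(4-allyl-2,6-dimethoxyphenoxy)-3-hydroxy-3-(3,4,5-trimethoxyphenyl)propyl 4-methylbenzenesulfonate F5. LiAlH4 in THF (0 °C → rt) reduces the tosylate to the methyl group and gives 17 directly, bypassing steps 5 to 9.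

Step 8 (hydride displacement of the β-branched, β-oxygenated tosylate). The SN2 reaction may be slow, or hydride may attack sulfur and return 14. The fallback sets out from 14 and comes back at 16. Iodination (I2, PPh3, imidazole, CH2Cl2) gives the iodide tert-butyl{[(1R,2S)-2-(4-allyl-2,6-dimethoxyphenoxy)-3-iodo-1-(3,4,5-trimethoxyphenyl)propyl]oxy}dimethylsilane F6, which has a better leaving group and no S–O cleavage pathway. NaBH4 in DMSO (rt to 50 °C) reduces it to 16. Zinc and tin-radical reductions are avoided because a β-aryloxy organometallic or radical could expel the phenol.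

**Further compounds**
F1 | step 4 | (S)-4-benzyl-3-[2-(4-allyl-2,6-dimethoxyphenoxy)acetyl]thiazolidine-2-thione | C=CCc1cc(OC)c(OCC(=O)N2[C@@H](Cc3ccccc3)CSC2=S)c(OC)c1
F2 | step 4 | (S)-4-benzyl-3-[(2S,3R)-2-(4-allyl-2,6-dimethoxyphenoxy)-3-hydroxy-3-(3,4,5-trimethoxyphenyl)propanoyl]thiazolidine-2-thione | C=CCc1cc(OC)c(O[C@H](C(=O)N2[C@@H](Cc3ccccc3)CSC2=S)[C@H](O)c2cc(OC)c(OC)c(OC)c2)c(OC)c1
F3 | step 4 | (S)-4-benzyl-3-[(2S,3R)-2-(4-allyl-2,6-dimethoxyphenoxy)-3-(tert-butyldimethylsilyloxy)-3-(3,4,5-trimethoxyphenyl)propanoyl]thiazolidine-2-thione | C=CCc1cc(OC)c(O[C@H](C(=O)N2[C@@H](Cc3ccccc3)CSC2=S)[C@H](O[Si](C)(C)C(C)(C)C)c2cc(OC)c(OC)c(OC)c2)c(OC)c1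
F4 | step 6 | (1R,2R)-2-(4-allyl-2,6-dimethoxyphenoxy)-1-(3,4,5-trimethoxyphenyl)propane-1,3-diol | C=CCc1cc(OC)c(O[C@H](CO)[C@H](O)c2cc(OC)c(OC)c(OC)c2)c(OC)c1
F5 | step 6 | (2R,3R)-2-(4-allyl-2,6-dimethoxyphenoxy)-3-hydroxy-3-(3,4,5-trimethoxyphenyl)propyl 4-methylbenzenesulfonate | C=CCc1cc(OC)c(O[C@H](COS(=O)(=O)c3ccc(C)cc3)[C@H](O)c2cc(OC)c(OC)c(OC)c2)c(OC)c1
F6 | step 8 | tert-butyl{[(1R,2S)-2-(4-allyl-2,6-dimethoxyphenoxy)-3-iodo-1-(3,4,5-trimethoxyphenyl)propyl]oxy}dimethylsilane | C=CCc1cc(OC)c(O[C@H](CI)[C@H](O[Si](C)(C)C(C)(C)C)c2cc(OC)c(OC)c(OC)c2)c(OC)c1
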